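**Strategy.** Everything rests on opening the 12-membered lactone ring (C1 carbonyl, O2) at C7–C8, the unfunctionalised CH2–CH2 bond in the middle of the heptamethylene bridge (C4–C10) between carbinol carbon C3 and the arene. A one-pot ring-closing olefin metathesis/hydrogenation of a diene, a dimethoxybenzoate bearing an ortho but-3-enyl arm and an (R)-hept-6-en-2-yl ester arm, closes this ring and delivers the saturated bridge in one operation, remote from every stereocentre; the ortho-disubstituted benzoate acts as the turn element. The cis-fused furo[2,3-b]chroman ketal is then grafted onto the arene by a hetero-Diels–Alder reaction of an ortho-quinone methide with (S)-3,5-dimethyl-2,3-dihydrofuran.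

Key step: step 4

Remark: the benzo-fused lactone is numbered as a 1H-2-benzoxacyclododecin-1-one (C1 carbonyl, O2, C3 carbinol, C4–C10 methylenes with C10 benzylic, C10a, C11–C14 arene positions, C14a). Compounds 1, 2, 4 and 12 and all reagents are assumed to be commercially available.

**Step 1**
Reactants: 1 (S)-propylene oxide; 2 but-3-en-1-ylmagnesium bromide
Product: 3 (S)-hept-6-en-2-ol
Conditions: CuI (10 mol %), THF, −30 → 0 °C; then H2O
Reagents that add atoms: none
Why: Copper-catalysed SN2 opening of the terminal epoxide by the Grignard reagent at the unsubstituted carbon leaves the stereocentre untouched, so the (S) configuration is retained.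

**Step 2**
Reactants: 4 2,4-dimethoxy-6-methylbenzoic acid; 3 (S)-hept-6-en-2-ol
Product: 5 (R)-hept-6-en-2-yl 2,4-dimethoxy-6-methylbenzoate
Conditions: PPh3, DIAD, toluene, 0 °C → rt
Reagents that add atoms: none
Why: In the Mitsunobu esterification the hindered 2,6-disubstituted acid reacts as a carboxylate nucleophile, so crowding at its carbonyl is irrelevant, and SN2 displacement of the oxyphosphonium inverts the carbinol centre from (S) to (R).

**Step 3**
Reactants: 5 (R)-hept-6-en-2-yl 2,4-dimethoxy-6-methylbenzoate
Product: 6 (R)-hept-6-en-2-yl 2-(but-3-en-1-yl)-4,6-dimethoxybenzoate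
Conditions: LDA (1.1 equiv), THF, −78 °C; allyl bromide, −78 → −40 °C
Reagents that add atoms: allyl bromide, C=CCBr
Why: Lateral lithiation of the ortho-toluate gives the ester-stabilised benzylic anion, which is alkylated by allyl bromide (SN2); the hindered secondary ester resists self-condensation and the carbinol centre is not involved.

**Step 4**
Reactants: 6 (R)-hept-6-en-2-yl 2-(but-3-en-1-yl)-4,6-dimethoxybenzoate
Product: 8 (3R)-12,14-dimethoxy-3-methyl-3,4,5,6,7,8,9,10-octahydro-1H-2-benzoxacyclododecin-1-one, via unsaturated macrolactone 7 (not isolated)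
Conditions: second-generation Grubbs catalyst (H2IMes)(PCy3)Cl2Ru=CHPh (5 mol %), ClCH2CH2Cl (2 mM), 60 °C; then H2 (7 bar), 70 °C
Reagents that add atoms: none
Why: The ruthenium benzylidene loads onto one terminal alkene, and [2+2] cycloaddition/cycloreversion through ruthenacyclobutanes (Chauvin mechanism) with the second alkene closes the ring and expels ethylene, whose escape drives the reaction; under hydrogen the carbene is converted into a ruthenium hydride that saturates the new C7=C8 bond in the same flask. The closest known reaction type is the ring-closing olefin metathesis of ortho-alkenyl benzoate esters to 12- and 14-membered resorcylic lactones, combined with the known tandem metathesis/hydrogenation by a single ruthenium precatalyst. The 12-membered lactone ring is closed by end-to-end macrocyclisation of two monosubstituted alkenes, not by a polar or radical cyclisation, so no Baldwin-type constraint applies. No stereocentre is created: the E/Z mixture of 7 is erased by hydrogenation, and the (R)-carbinol centre C3, three carbons from the nearest alkene, is untouched. The step needs ring closure to win over acyclic diene metathesis oligomerisation; this is secured by the ortho relationship of the two arms on the arene, by the ester being twisted out of the ring plane by its two ortho substituents so that the heptenyl chain folds over the butenyl arm, and by 2 mM dilution. Only the disubstituted alkene should be hydrogenated, since the arene, the ester and the aryl methyl ethers are inert to the ruthenium hydride under these conditions.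

**Step 5**
Reactants: 8 (3R)-12,14-dimethoxy-3-methyl-3,4,5,6,7,8,9,10-octahydro-1H-2-benzoxacyclododecin-1-one
Product: 9 (3R)-12,14-dimethoxy-3-methyl-1-oxo-3,4,5,6,7,8,9,10-octahydro-1H-2-benzoxacyclododecine-11-carbaldehyde
Conditions: Cl2CHOMe (1.5 equiv), TiCl4 (2.2 equiv), CH2Cl2, −78 → 0 °C; then H2O
Reagents that add atoms: dichloromethyl methyl ether, COC(Cl)Cl; water, O
Why: Rieche formylation (Friedel–Crafts attack of the chloro(methoxy)carbenium ion, then hydrolysis) should occur at C11, which is para to the 14-methoxy and ortho to the 12-methoxy group, as in 3,5-dimethoxytoluene-type arenes, and not at C13, which is shielded between two methoxy groups.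

**Step 6**
Reactants: 9 (3R)-12,14-dimethoxy-3-methyl-1-oxo-3,4,5,6,7,8,9,10-octahydro-1H-2-benzoxacyclododecine-11-carbaldehyde
Product: 10 (3R)-12-hydroxy-14-methoxy-3-methyl-1-oxo-3,4,5,6,7,8,9,10-octahydro-1H-2-benzoxacyclododecine-11-carbaldehyde
Conditions: BCl3 (1.1 equiv), CH2Cl2, −78 → −20 °C; then H2O
Reagents that add atoms: none
Why: Chelation-controlled ether cleavage: BCl3 binds the coplanar, most Lewis-basic aldehyde oxygen and the neighbouring 12-methoxy oxygen in a six-membered chelate and chloride removes that methyl group (SN2), whereas the 14-methoxy group sits beside the less basic lactone carbonyl, which is twisted out of the arene plane, and should survive one equivalent at low temperature.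

**Step 7**
Reactants: 10 (3R)-12-hydroxy-14-methoxy-3-methyl-1-oxo-3,4,5,6,7,8,9,10-octahydro-1H-2-benzoxacyclododecine-11-carbaldehyde
Product: 11 (3R)-12-hydroxy-11-(hydroxymethyl)-14-methoxy-3-methyl-3,4,5,6,7,8,9,10-octahydro-1H-2-benzoxacyclododecin-1-one
Conditions: NaBH4, THF/MeOH, 0 °C; neutral work-up, used crude
Reagents that add atoms: none
Why: Chemoselective borohydride reduction of the aldehyde in the presence of the hindered lactone gives the ortho-hydroxybenzyl alcohol; short time and low temperature avoid over-reduction through the quinone methide.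

**Step 8**
Reactants: 12 (R)-4-benzyl-3-propionyloxazolidin-2-one
Product: 13 (R)-4-benzyl-3-[(S)-2-methylpent-4-ynoyl]oxazolidin-2-one
Conditions: NaN(SiMe3)2, THF, −78 °C; propargyl bromide, −78 → −40 °C
Reagents that add atoms: propargyl bromide, C#CCBr
Why: Evans asymmetric alkylation: the sodium-chelated Z-enolate is alkylated on the face opposite the benzyl group of the auxiliary, which sets the new α-stereocentre as (S).

**Step 9**
Reactants: 13 (R)-4-benzyl-3-[(S)-2-methylpent-4-ynoyl]oxazolidin-2-one
Product: 14 (S)-2-methylpent-4-yn-1-ol
Conditions: LiBH4, Et2O, MeOH (1 equiv), 0 °C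
Reagents that add atoms: none
Why: Reductive cleavage of the N-acyl oxazolidinone by LiBH4 gives the primary alcohol without touching the α-stereocentre and releases the auxiliary for recovery.

**Step 10**
Reactants: 14 (S)-2-methylpent-4-yn-1-ol
Product: 16 (S)-3,5-dimethyl-2,3-dihydrofuran, via exocyclic enol ether 15 (not isolated)
Conditions: NaNH2 (5 mol %), neat, 110 °C; then PPTS (7 mol %), 40 °C; distil from K2CO3
Reagents that add atoms: none
Why: Base-catalysed alkynol cycloisomerisation (5-exo-dig addition of the alkoxide to the alkyne) gives the exocyclic enol ether 15, which the slight excess of the mild acid should equilibrate through the 2-methyl oxocarbenium ion to the more substituted endocyclic enol ether; neither event involves the methyl-bearing stereocentre, which stays (S).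

**Step 11**
Reactants: 11 (3R)-12-hydroxy-11-(hydroxymethyl)-14-methoxy-3-methyl-3,4,5,6,7,8,9,10-octahydro-1H-2-benzoxacyclododecin-1-one; 16 (S)-3,5-dimethyl-2,3-dihydrofuran (3 equiv)
Product: 18 lasiodiplactone A, via ortho-quinone methide 17 (not isolated)
Conditions: toluene, sealed tube, 120 °C
Reagents that add atoms: none
Why: Thermal 1,4-dehydration of the ortho-hydroxybenzyl alcohol gives quinone methide 17, which the electron-rich enol ether traps in an inverse-electron-demand hetero-Diels–Alder reaction: the enol ether β-carbon bonds to the exocyclic methylene and the oxygen-bearing carbon to the quinone oxygen, suprafacial addition makes the 5/6 ring fusion cis, and approach anti to the allylic methyl of 16 sets the ring-fusion CH and the ketal carbon (both S) relative to the (S)-methyl centre.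

**Compound list**

1 | (S)-propylene oxide [(S)-2-methyloxirane] | C[C@H]1CO1 | starting material
2 | but-3-en-1-ylmagnesium bromide | C=CCC[Mg]Br | starting material
3 | (S)-hept-6-en-2-ol | C[C@H](O)CCCC=C | intermediate
4 | 2,4-dimethoxy-6-methylbenzoic acid | COc1cc(OC)cc(C)c1C(=O)O | starting material
5 | (R)-hept-6-en-2-yl 2,4-dimethoxy-6-methylbenzoate | COc1cc(OC)cc(C)c1C(=O)O[C@H](C)CCCC=C | intermediate
6 | (R)-hept-6-en-2-yl 2-(but-3-en-1-yl)-4,6-dimethoxybenzoate | COc1cc(OC)cc(CCC=C)c1C(=O)O[C@H](C)CCCC=C | intermediate
7 | (3R)-12,14-dimethoxy-3-methyl-3,4,5,6,9,10-hexahydro-1H-2-benzoxacyclododecin-1-one (C7=C8 alkene, E/Z mixture) | COc1cc(OC)cc2c1C(=O)O[C@H](C)CCCC=CCC2 | intermediate (not isolated)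
8 | (3R)-12,14-dimethoxy-3-methyl-3,4,5,6,7,8,9,10-octahydro-1H-2-benzoxacyclododecin-1-one (lasiodiplodin methyl ether) | COc1cc(OC)cc2c1C(=O)O[C@H](C)CCCCCCC2 | intermediate
9 | (3R)-12,14-dimethoxy-3-methyl-1-oxo-3,4,5,6,7,8,9,10-octahydro-1H-2-benzoxacyclododecine-11-carbaldehyde | COc1cc(OC)c(C=O)c2c1C(=O)O[C@H](C)CCCCCCC2 | intermediate
10 | (3R)-12-hydroxy-14-methoxy-3-methyl-1-oxo-3,4,5,6,7,8,9,10-octahydro-1H-2-benzoxacyclododecine-11-carbaldehyde | COc1cc(O)c(C=O)c2c1C(=O)O[C@H](C)CCCCCCC2 | intermediate
11 | (3R)-12-hydroxy-11-(hydroxymethyl)-14-methoxy-3-methyl-3,4,5,6,7,8,9,10-octahydro-1H-2-benzoxacyclododecin-1-one | COc1cc(O)c(CO)c2c1C(=O)O[C@H](C)CCCCCCC2 | intermediate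
12 | (R)-4-benzyl-3-propionyloxazolidin-2-one | CCC(=O)N1[C@H](Cc2ccccc2)COC1=O | starting material
13 | (R)-4-benzyl-3-[(S)-2-methylpent-4-ynoyl]oxazolidin-2-one | C#CC[C@H](C)C(=O)N1[C@H](Cc2ccccc2)COC1=O | intermediate
14 | (S)-2-methylpent-4-yn-1-ol | C#CC[C@H](C)CO | intermediate
15 | (S)-4-methyl-2-methylidenetetrahydrofuran | C=C1C[C@H](C)CO1 | intermediate (not isolated)
16 | (S)-3,5-dimethyl-2,3-dihydrofuran | CC1=C[C@H](C)CO1 | intermediate
17 | ortho-quinone methide, (3R)-14-methoxy-3-methyl-11-methylidene-3,4,5,6,7,8,9,10-octahydro-1H-2-benzoxacyclododecine-1,12(11H)-dione | COC1=CC(=O)C(=C)C2=C1C(=O)O[C@H](C)CCCCCCC2 | intermediate (not isolated)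
18 | lasiodiplactone A: (R) at the lactone carbinol carbon; cis-fused furo[2,3-b]chroman ketal with (S) ring-fusion CH, (S) CH(CH3) carbon and (S) ketal carbon; ketal methyl, ring-fusion H and secondary methyl on one face of the tetrahydrofuran ring | COc1cc2c(c3c1C(=O)O[C@H](C)CCCCCCC3)C[C@H]1[C@H](C)CO[C@@]1(C)O2 | target

**Step count.** Total: 11 steps. Longest linear sequence: 8 steps (steps 1, 2, 3, 4, 5, 6, 7 and 11); the dihydrofuran branch (steps 8–10) joins at step 11.

**Steps most likely to fail**

1. Step 11. The quinone methide may oligomerise, and under the hot, weakly acidic conditions the enol ether may react through a small share of its exocyclic isomer and give a spiroketal. The face of the dihydrofuran may also be discriminated only moderately at 120 °C. The fallback sets out from salicylaldehyde 10 and generates the quinone methide anionically at low temperature. Boc2O, iPr2NEt and catalytic DMAP in CH2Cl2 should give the aryl tert-butyl carbonate of the aldehyde F1. BH3·THF at 0 °C should reduce the aldehyde without forming a free alkoxide and give the O-Boc salicyl alcohol F2. Treatment of F2 with tBuMgCl in Et2O at −78 °C → rt in the presence of 16 should move the Boc group to the benzylic oxygen and eliminate tert-butyl carbonate. This forms quinone methide 17 under non-acidic conditions, where the enol ether cannot isomerise and the cycloaddition should be more face-selective. The fallback comes back to the route at target 18.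

2. Step 5. The electrophile may attack C13 as well as C11, and TiCl4 may cleave a methyl ether prematurely. The fallback sets out from 8 and replaces the Friedel–Crafts formylation by halogenation and metalation. NBS in MeCN at 0 °C should brominate at C11, the site para to the 14-methoxy group that halogenating agents prefer in this class of arenes. This gives the (3R)-11-bromo-12,14-dimethoxy lactone F3. Bromine–lithium exchange with nBuLi in THF at −90 °C, which should be faster than attack on the hindered lactone, and quenching with DMF should give aldehyde 9, where the fallback comes back to the route.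

3. Step 6. BCl3 may also cleave the 14-methoxy group next to the lactone carbonyl, or may open the lactone. The fallback sets out from 8 and bypasses steps 5 and 6 by reversing the order of phenol release and formylation. NaSEt in DMF at 110 °C should cleave the unhindered 12-methoxy group para to the ester by SN2 attack at methyl and give (R)-lasiodiplodin F4. Magnesium-mediated ortho-formylation (MgCl2, Et3N, paraformaldehyde, MeCN, reflux) should then place the formyl group at C11, ortho to the phenol and para to the methoxy group. The fallback comes back to the route at salicylaldehyde 10.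

**Further compounds**

F1 | step 11 | tert-butyl (3R)-11-formyl-14-methoxy-3-methyl-1-oxo-3,4,5,6,7,8,9,10-octahydro-1H-2-benzoxacyclododecin-12-yl carbonate | COc1cc(OC(=O)OC(C)(C)C)c(C=O)c2c1C(=O)O[C@H](C)CCCCCCC2
F2 | step 11 | tert-butyl (3R)-11-(hydroxymethyl)-14-methoxy-3-methyl-1-oxo-3,4,5,6,7,8,9,10-octahydro-1H-2-benzoxacyclododecin-12-yl carbonate | COc1cc(OC(=O)OC(C)(C)C)c(CO)c2c1C(=O)O[C@H](C)CCCCCCC2
F3 | step 5 | (3R)-11-bromo-12,14-dimethoxy-3-methyl-3,4,5,6,7,8,9,10-octahydro-1H-2-benzoxacyclododecin-1-one | COc1cc(OC)c(Br)c2c1C(=O)O[C@H](C)CCCCCCC2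
F4 | step 6 | (R)-lasiodiplodin, (3R)-12-hydroxy-14-methoxy-3-methyl-3,4,5,6,7,8,9,10-octahydro-1H-2-benzoxacyclododecin-1-one | COc1cc(O)cc2c1C(=O)O[C@H](C)CCCCCCC2
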